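**Strategy.** Everything rests on disconnecting C2–C3 of the pyrrole ring and re-attaching C2 to the sulfur carried by C3. The feature exploited is the vicinal pair C2–SMe/C3–S next to N1. These atoms map onto N1=C2(SMe)–S3–C4H2 of a six-membered 4H-3,1-benzothiazine. Deprotonation at benzylic C4 makes C2 migrate from S3 to C4. This single operation forms C2–C3, contracts the thiazine to the pyrrole ring and liberates the C3 thiolate, which iodomethane caps in the same flask. The precursor is 5,6,7-tribromo-2-(methylsulfanyl)-4H-3,1-benzothiazine, assembled from an o-(bromomethyl)aryl isothiocyanate, hydrosulfide and iodomethane. Its bromine pattern is fixed early on 3-methyl-4-nitroaniline.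

Key step: step 7

Assumption: the indole N–H formed in step 7 is taken to be more acidic than C4–H of the benzothiazine, which fixes the base at two equivalents; NaSH is used as its commercial hydrate.

**Step 1**
Reactants: 1 3-methyl-4-nitroaniline
Product: 2 2,6-dibromo-3-methyl-4-nitroaniline
Conditions: Br2 (2.2 equiv), AcOH, 20 to 50 °C
Reagents that add atoms: bromine, BrBr
Why: Electrophilic aromatic bromination, in which the amino group activates its two ortho carbons C2 and C6 (para is blocked by the nitro group, to which both are meta), as in the standard dibromination of 4-nitroaniline, and the deactivated ring should stop there.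

**Step 2**
Reactants: 2 2,6-dibromo-3-methyl-4-nitroaniline
Product: 4 1,2,3-tribromo-4-methyl-5-nitrobenzene, via arenediazonium bromide 3 (not isolated)
Conditions: t-BuONO (1.5 equiv), CuBr2 (1.2 equiv), MeCN, 0 to 65 °C
Reagents that add atoms: CuBr2, [Cu+2].[Br-].[Br-]; tert-butyl nitrite, CC(C)(C)ON=O (its nitrogen stays only in 3)
Why: Sandmeyer bromination in its aprotic alkyl nitrite form, which diazotises weakly basic 2,6-dihalo-4-nitroanilines without strong acid and transfers bromine from copper to the aryl radical, so the third bromine enters exactly at the former amino carbon.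

**Step 3**
Reactants: 4 1,2,3-tribromo-4-methyl-5-nitrobenzene
Product: 5 3,4,5-tribromo-2-methylaniline
Conditions: Fe powder, NH4Cl, EtOH–H2O, 80 °C
Reagents that add atoms: none
Why: Béchamp-type iron reduction of a nitroarene under near-neutral conditions, which leaves aryl C–Br bonds untouched where catalytic hydrogenation would endanger them.

**Step 4**
Reactants: 5 3,4,5-tribromo-2-methylaniline; 6 thiophosgene
Product: 7 1,2,3-tribromo-5-isothiocyanato-4-methylbenzene
Conditions: CSCl2 (1.2 equiv), NaHCO3, CH2Cl2–H2O, 0 °C to rt
Reagents that add atoms: thiophosgene 6, S=C(Cl)Cl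
Why: Thiophosgenation of an aniline (N-thioacylation, then loss of HCl), which is reliable for weakly nucleophilic haloanilines whose dithiocarbamate formation with CS2 is sluggish, and which masks nitrogen for the next step while installing the future C2.

**Step 5**
Reactants: 7 1,2,3-tribromo-5-isothiocyanato-4-methylbenzene
Product: 8 1,2,3-tribromo-4-(bromomethyl)-5-isothiocyanatobenzene
Conditions: NBS (1.05 equiv), AIBN (10 mol %), PhCF3, 90 °C
Reagents that add atoms: N-bromosuccinimide, O=C1CCC(=O)N1Br
Why: Wohl–Ziegler benzylic bromination, a reaction known for o-tolyl isothiocyanate itself, in which the NCS group tolerates the radical chain, the deactivated ring offers no site for electrophilic bromine, and the two ortho substituents slow a second bromination.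

**Step 6**
Reactants: 8 1,2,3-tribromo-4-(bromomethyl)-5-isothiocyanatobenzene; 9 iodomethane
Product: 11 5,6,7-tribromo-2-(methylsulfanyl)-4H-3,1-benzothiazine, via benzothiazine-2-thione 10 (not isolated)
Conditions: NaSH hydrate (1.05 equiv), DMF, 0 °C; then K2CO3, MeI (1.1 equiv), 0 °C to rt
Reagents that add atoms: sodium hydrosulfide, [Na+].[SH-]; iodomethane 9, CI
Why: Addition of a sulfur nucleophile to an aryl isothiocyanate coupled with intramolecular SN2 at the benzylic bromide is a known entry to 4H-3,1-benzothiazines, here whichever electrophile hydrosulfide attacks first leads to the same six-membered thione 10, and its soft thiocarbonyl sulfur is then alkylated by MeI (S-alkylation of a cyclic dithiocarbamate).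

**Step 7**
Reactants: 11 5,6,7-tribromo-2-(methylsulfanyl)-4H-3,1-benzothiazine; 9 iodomethane
Product: 15 4,5,6-tribromo-2,3-bis(methylsulfanyl)-1H-indole, via thiirane-fused potassium indolinide 12 (not isolated), via dipotassium indolide-3-thiolate 13 (not isolated), via potassium indole-3-thiolate 14 (not isolated)
Conditions: KN(SiMe3)2 (2.2 equiv), THF, −78 to 0 °C (11 added slowly to the base); AcOH (1.2 equiv, in THF), −78 °C; MeI (1.05 equiv), −78 to 0 °C
Reagents that add atoms: iodomethane 9, CI; KN(SiMe3)2, C[Si](C)(C)[N-][Si](C)(C)C.[K+] (its potassium stays only in 12 to 14)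
Why: Proposed new method: KN(SiMe3)2 removes a proton from C4 of 11, the most acidic site because it is benzylic to the electron-poor tribromoarene and alpha to the thioimidate sulfur S3, and the carbanion adds to C2 of the C2=N1 bond to give the thiirane-fused indolinide 12, in which the C2–C3 bond of the indole already exists. The nitrogen lone pair of 12 then rebuilds C2=N1 and pushes out the strained ring sulfur, so that C2 has moved from S3 to C4 in a net anionic [1,2]-shift, and the second equivalent of base takes the C3 proton to give the aromatic dianion 13. The closest known reaction types are the [1,2]-thia-Wittig rearrangement, the 1,2-shift of acyl and carbamoyl groups from a heteroatom to an adjacent benzylic carbanion, and base-induced contractions of 1,3-thiazines through thiiranes, which normally end in loss of sulfur rather than in its capture. The bond-forming event is a 3-exo-trig closure (the C=N bond lies outside the three-membered ring), the pyrrole ring then arises by contraction of the thiazine when the S–C2 bond breaks, and no stereocentre has to be controlled because the two in racemic, necessarily cis-fused 12 vanish on aromatisation. Two selectivities are needed: deprotonation at C4 and not at C8–H or SCH3, secured by the double activation of C4 and by slow addition of 11 to cold base, which also keeps bromine migration down, and opening of the thiirane at C2–S and not loss of MeS− or of sulfur, secured by ring strain, by the absence of any thiophile and by aromatisation being open only along this path. Two equivalents of base are used since the N–H that forms is more acidic than C4–H of 11 and would otherwise quench unreacted carbanion, and AcOH then reprotonates N1 and destroys surplus base, so that MeI meets only the soft thiolate of 14 and S-methylation (SN2) gives 15 without N-methylation.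

**Compound list**
1 | 3-methyl-4-nitroaniline | Cc1cc(N)ccc1[N+](=O)[O-] | starting material
2 | 2,6-dibromo-3-methyl-4-nitroaniline | Cc1c(Br)c(N)c(Br)cc1[N+](=O)[O-] | intermediate
3 | 2,6-dibromo-3-methyl-4-nitrobenzenediazonium bromide | Cc1c(Br)c([N+]#N)c(Br)cc1[N+](=O)[O-].[Br-] | intermediate
4 | 1,2,3-tribromo-4-methyl-5-nitrobenzene (2,3,4-tribromo-6-nitrotoluene) | Cc1c(Br)c(Br)c(Br)cc1[N+](=O)[O-] | intermediate
5 | 3,4,5-tribromo-2-methylaniline | Cc1c(N)cc(Br)c(Br)c1Br | intermediate
6 | thiophosgene | S=C(Cl)Cl | starting material
7 | 1,2,3-tribromo-5-isothiocyanato-4-methylbenzene | Cc1c(N=C=S)cc(Br)c(Br)c1Br | intermediate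
8 | 1,2,3-tribromo-4-(bromomethyl)-5-isothiocyanatobenzene | BrCc1c(N=C=S)cc(Br)c(Br)c1Br | intermediate
9 | iodomethane | CI | starting material
10 | 5,6,7-tribromo-1,4-dihydro-2H-3,1-benzothiazine-2-thione | S=C1Nc2cc(Br)c(Br)c(Br)c2CS1 | intermediate
11 | 5,6,7-tribromo-2-(methylsulfanyl)-4H-3,1-benzothiazine | CSC1=Nc2cc(Br)c(Br)c(Br)c2CS1 | intermediate
12 | potassium 4,5,6-tribromo-2,3-epithio-2-(methylsulfanyl)indolin-1-ide (thiirane fused across C2–C3 of the indoline; racemic, the cis fusion is the only one possible) | CSC12[N-]c3cc(Br)c(Br)c(Br)c3C1S2.[K+] | intermediate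
13 | dipotassium 4,5,6-tribromo-2-(methylsulfanyl)indol-1-ide-3-thiolate | CSc1[n-]c2cc(Br)c(Br)c(Br)c2c1[S-].[K+].[K+] | intermediate
14 | potassium 4,5,6-tribromo-2-(methylsulfanyl)-1H-indole-3-thiolate (the salt of 4,5,6-tribromo-2-(methylsulfanyl)-1H-indole-3-thiol) | CSc1[nH]c2cc(Br)c(Br)c(Br)c2c1[S-].[K+] | intermediate
15 | 4,5,6-tribromo-2,3-bis(methylsulfanyl)-1H-indole | CSc1[nH]c2cc(Br)c(Br)c(Br)c2c1SC | target

Total step count: 7. Longest linear sequence: 7 steps (from 1).

**Steps most likely to fail**

1. Step 7 (the step that bears the label). The rearrangement may stall at the carbanion. The thiirane may extrude sulfur or expel methanethiolate instead of opening. The amide base may also set off bromine migration on the arene. The fallback uses known chemistry only, sets out from 4 and comes back at 15. A Leimgruber–Batcho sequence converts 4 with Me2NCH(OMe)2 in DMF at 110 °C into (E)-N,N-dimethyl-2-(2,3,4-tribromo-6-nitrophenyl)ethen-1-amine F1. Fe in AcOH then closes this reductively to 4,5,6-tribromo-1H-indole F2. Electrophilic sulfenylation with MeSCl (from MeSSMe and SO2Cl2, CH2Cl2, 0 °C) should give 4,5,6-tribromo-3-(methylsulfanyl)-1H-indole F3. A second equivalent of MeSCl attacks C3 again, one MeS group shifts to C2, and proton loss delivers 15.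

2. Step 5. Over-bromination at the benzylic carbon, or consumption of the isothiocyanate sulfur by bromine, may erode the monobromide. The fallback sets out from 4 and comes back at 10. It functionalises the methyl group before any sulfur is present and then closes the ring with CS2, which supplies C2 and both sulfurs.
   - NBS and AIBN in PhCF3 give 1,2,3-tribromo-4-(bromomethyl)-5-nitrobenzene F4.
   - CaCO3 in refluxing dioxane–H2O hydrolyses it to (2,3,4-tribromo-6-nitrophenyl)methanol F5.
   - Fe and NH4Cl reduce this to (6-amino-2,3,4-tribromophenyl)methanol F6.
   - HBr in AcOH converts it into 3,4,5-tribromo-2-(bromomethyl)anilinium bromide F7.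
   - CS2 with K2CO3 in DMF forms the dithiocarbamate, which alkylates itself intramolecularly to 10.
   - Compound 10 is then methylated as in the second half of step 6.

3. Step 6. Hydrosulfide may bridge two benzylic carbons and start oligomerisation, and part of the later methylation may go to nitrogen. The fallback sets out from 8 and comes back at 11 without any new compound. NaSMe (1.0 equiv, THF, −40 to 0 °C) adds to the isothiocyanate carbon, so the C2–SMe bond is made by addition and not by alkylation. The resulting dithiocarbamate anion closes the ring by intramolecular SN2 at the crowded benzylic bromide. This is the known behaviour of o-(bromomethyl)phenyl isothiocyanate towards thiolates.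

**Further compounds**
F1 | step 7 | (E)-N,N-dimethyl-2-(2,3,4-tribromo-6-nitrophenyl)ethen-1-amine | CN(C)/C=C/c1c(Br)c(Br)c(Br)cc1[N+](=O)[O-]
F2 | step 7 | 4,5,6-tribromo-1H-indole | Brc1cc2[nH]ccc2c(Br)c1Br
F3 | step 7 | 4,5,6-tribromo-3-(methylsulfanyl)-1H-indole | CSc1c[nH]c2cc(Br)c(Br)c(Br)c12
F4 | step 5 | 1,2,3-tribromo-4-(bromomethyl)-5-nitrobenzene | BrCc1c(Br)c(Br)c(Br)cc1[N+](=O)[O-]
F5 | step 5 | (2,3,4-tribromo-6-nitrophenyl)methanol | OCc1c(Br)c(Br)c(Br)cc1[N+](=O)[O-]
F6 | step 5 | (6-amino-2,3,4-tribromophenyl)methanol | Nc1cc(Br)c(Br)c(Br)c1CO
F7 | step 5 | 3,4,5-tribromo-2-(bromomethyl)anilinium bromide | [NH3+]c1cc(Br)c(Br)c(Br)c1CBr.[Br-]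
F0 | step 6 | none | none
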